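Remark on the chemistry: the SMILES is read as the trans-(2S,3R) isomer. Benzofuran numbering (O1, C2, C3, C3a, C4 to C7, C7a) is used throughout; ring A is the acetyl-bearing benzo ring and ring B the 4-hydroxy-3,5-dimethoxyphenyl ring.

## The problem

The target 18 is a dihydrobenzofuran neolignan. Ring A, carrying an acetyl group at C5 and a methoxy group at C7, is fused through C3a and C7a to a dihydrofuran ring whose C2 bears ring B and whose C3 bears a hydroxymethyl group. The two adjacent stereocentres are trans, (2S,3R), and a single enantiomer is required. C2 is a benzylic ether carbon that traces back to a secondary carbinol, so it can be set by one asymmetric operation and then direct C3, because trans is the favoured arrangement on this ring. The reverse relay is not available. C2 is the labile centre, since its C–O bond can open through a quinone methide once the para hydroxyl of ring B is free, or by ionisation in acid. C3 cannot be epimerised at the alcohol oxidation level, so a cis isomer must be removed and not equilibrated: inverting its C2 would lead into the enantiomeric series. The groups that restrict the reagents are the free phenol para to C2, the enolisable methyl ketone, the benzylic C2–O bond (hydrogenolysis, strong acid) and the primary alcohol. The feature that opens the molecule is C3: it carries the ring A carbon C3a and a CH2–O arm, next to C2. That is the pattern left when an aryl radical at C3a closes 5-exo onto a vinyl group on C2 and the exocyclic primary radical is captured by an oxygen-centred radical. Because O1 is ortho to C3a and para to the acetyl group, both the radical precursor (a diazonium group, from a nitro group) and the ether bond (an SNAr activated by nitro and acetyl) follow from nitration of acetovanillone 6 at C5.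

## Retrosynthesis

**18 back to 16 (no skeletal bonds).** The phenol of ring B is masked as its triisopropylsilyl ether (17) and the primary alcohol as the O-alkyl hydroxylamine of 2,2,6,6-tetramethylpiperidine (16). The silyl group stays until the last step because a free para phenol would make C2 labile. The N–O bond is cut before it, with zinc in acetic acid, while ring B is still protected. Both unmaskings are mild and leave the ketone and the two stereocentres alone.

**16 back to 13 and 15 (C3–C3a and CH2–O).** The aryl radical at C3a is generated from the diazonium salt 13 by electron transfer from TEMPONa 15, itself made from TEMPO 14. Ring closure onto the vinyl group forms the dihydrofuran ring and C3, and the TEMPO released in the electron transfer caps the primary radical. A cut of O1–C7a or of C2–C3 would leave two stereocentres to be made in an open chain. This cut leaves one, C2, outside any ring and asks the ring closure to set C3 trans to it. The precursor 13 is an aryl allyl ether with a single stereocentre. The forward step must cyclise faster than the aryl radical is intercepted and must prefer the trans product.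

**13 back to 11 (functional group changes at C3a).** The diazonium group comes from the aniline 12 and the aniline from the nitro compound 11. The nitro group is chosen because it serves twice: as latent radical precursor and as activator for the ether-forming step. The reduction must spare the terminal alkene, the ketone and the ionisable allylic benzylic ether, which rules out hydrogenation and acidic metal reductions. The diazotisation must be free of mineral acid for the same reason.

**11 back to 9 and 5 (O1–C7a).** The aryl ether is cut on the aryl side, giving the aryl chloride 9 and the (S)-allylic alcohol 5, which reacts as its potassium alkoxide 10. Cutting on the alkyl side would require substitution at a carbinol carbon that is both benzylic and allylic, where ionisation and allylic transposition would erode configuration and regiochemistry. The SNAr leaves the C–O bond of the carbinol intact, so the configuration of 5 passes unchanged into C2. The chloride sits ortho to the nitro group and para to the acetyl group, which is the activation the step needs. The enolisable ketone is the price, and it is addressed with stoichiometric base and inverse addition.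

**9 back to 6 (C–Cl and C–N on ring A).** Chloride 9 comes from nitrophenol 7 by chlorodehydroxylation through the O-aryl iminium salt 8, and 7 from acetovanillone 6 by nitration ortho to the hydroxyl group. Ring A is thus purchased with its acetyl and methoxy groups in place. Two steps suffice because the hydroxyl group both directs the nitration and becomes the leaving group.

**5 back to 1 and 3 (C–C bond to the vinyl group).** The (S)-alcohol 5 is the unreacted enantiomer of a lipase resolution of the racemic alcohol 4. Alcohol 4 comes from vinylmagnesium bromide 3 and the silylated aldehyde 2, and 2 from syringaldehyde 1. A resolution is preferred to a catalytic asymmetric vinylation because it can be driven to high enantiopurity on a cheap early intermediate. The triisopropylsilyl group is chosen because it must survive an alkoxide, a diazotisation, TEMPONa and zinc in acetic acid.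

## Roads not taken

**Alternative 1: ring A built by a pyrone Diels–Alder reaction.** The cut is at C7–C7a and C3a–C4, so ring A is made last. In the forward step the lactone-derived silyl ketene acetal A2 and the methoxy pyrone ester A3 undergo a [4+2] cycloaddition, and loss of CO2 and silanol then gives the benzofuran ester A1.
- Merits: both stereocentres are set on a butyrolactone, where the trans arrangement can be reached under thermodynamic control. The pyrone fixes the substitution pattern of ring A, and no diazonium salt is involved.
- Weak points: A1 carries a methyl ester at C5, so the acetyl group costs a further ester-to-ketone sequence. A2 needs an enantioselective synthesis of a trans-disubstituted lactone with two stereocentres. In the aromatisation the acetal carbon C7a bears both the silyloxy group and the ring oxygen, and expulsion of the ring oxygen would open the dihydrofuran. The 3-methoxy group also makes A3 a less electron-poor diene, so heating is likely.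
- Comparison: this road is better in the certainty of the trans relationship. Against that the chosen plan sets a shorter sequence, an acetyl group present from the first step, and two aromatic rings that are purchased and not built.

**Alternative 2: flavanone ring contraction with PhI(OAc)2.** The C3–C3a bond is made by a 1,2-aryl shift. The (S)-flavanone A5, treated with PhI(OAc)2 and H2SO4 in trimethyl orthoformate, lets ring A migrate from C4 to C3 and gives the trans ester A4.
- Merits: flavanones are easy to assemble, and this type of ring contraction gives trans 2-aryl-2,3-dihydrobenzofuran-3-carboxylates. In diastereoselectivity it is probably more dependable than a radical closure.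
- Weak points: A5 must be a single enantiomer, and flavanones racemise by reversible ring opening to the chalcone in acid or base. The electron-rich ring B competes for migration and is open to oxidation by trivalent iodine, hence the deactivating pivalate. A methyl ketone would not survive the oxidant, hence the bromide placeholder. After A4 there remain the ester reduction, a Pd(PPh3)4-catalysed Stille coupling with a 1-alkoxyvinyl stannane to install the acetyl group, and the pivalate removal. C3 of A4 is α to an ester and β to the ring oxygen, so base can open the ring and erase both stereocentres.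
- Comparison: the length up to the key intermediate is similar. The chosen plan sets against the better diastereocontrol a C3 that is formed directly at the non-epimerisable alcohol level, a ketone that needs no placeholder, and a stereocentre that is not exposed to reversible ring opening before the ring is closed.

**Alternative 3: acetyl-activated SNAr closure of the ring oxygen.** The cut is at O1–C7a. KOtBu deprotonates the carbinol of the open-chain fluoro ketone A7, and the alkoxide displaces fluoride para to the acetyl group to give A6.
- Merits: the closure is intramolecular, stereospecific and poses no selectivity question. It is probably the most dependable ring-forming step of the four.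
- Weak points: the whole stereochemical problem moves into A7, an open chain with two adjacent stereocentres and two aryl groups. It would have to be built by an auxiliary-controlled aldol reaction and reduction, with the ketone masked during enolate and hydride chemistry. The fluorinated ring A building block does not descend from acetovanillone in a few steps. Trityl and methoxymethyl groups add two deprotections.
- Comparison: this road is better in the reliability of the key step and in stereochemical certainty. The chosen plan sets against it roughly half the number of steps, one purchased stereocentre, and the second stereocentre made in the ring-forming step itself.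

Key step: step 9

## Route

Step 1
Reactants: 1 syringaldehyde (4-hydroxy-3,5-dimethoxybenzaldehyde)
Product: 2 3,5-dimethoxy-4-(triisopropylsilyloxy)benzaldehyde
Conditions: TIPSCl, imidazole, DMF, rt
Reagents that add atoms: chlorotriisopropylsilane, CC(C)[Si](Cl)(C(C)C)C(C)C
Why: Silylation of a phenol with a silyl chloride and imidazole; the hindered triisopropylsilyl ether is chosen to withstand the alkoxide, nitrosonium, TEMPONa and zinc/acetic acid steps that follow.

Step 2
Reactants: 2 3,5-dimethoxy-4-(triisopropylsilyloxy)benzaldehyde; 3 vinylmagnesium bromide
Product: 4 racemic 1-[3,5-dimethoxy-4-(triisopropylsilyloxy)phenyl]prop-2-en-1-ol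
Conditions: THF, −78 to 0 °C; aqueous NH4Cl
Reagents that add atoms: none
Why: Grignard 1,2-addition to an aromatic aldehyde; the aryl silyl ether is inert and the product is the racemic allylic alcohol.

Step 3
Reactants: 4 racemic 1-[3,5-dimethoxy-4-(triisopropylsilyloxy)phenyl]prop-2-en-1-ol
Product: 5 (1S)-1-[3,5-dimethoxy-4-(triisopropylsilyloxy)phenyl]prop-2-en-1-ol
Conditions: immobilised Candida antarctica lipase B (Novozym 435), vinyl acetate, tBuOMe, 30 °C, stopped just past half conversion
Reagents that add atoms: none
Why: Lipase-catalysed kinetic resolution by irreversible transesterification; by the empirical rule for secondary alcohols (aryl large, vinyl medium) the (R)-enantiomer should be acylated, leaving the (S)-alcohol. Running slightly past half conversion should raise the enantiopurity of the recovered alcohol, and this centre becomes C2 of the target.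

Step 4
Reactants: 6 acetovanillone (1-(4-hydroxy-3-methoxyphenyl)ethanone)
Product: 7 1-(4-hydroxy-3-methoxy-5-nitrophenyl)ethanone
Conditions: HNO3 (65%), AcOH, 10–15 °C
Reagents that add atoms: nitric acid, O[N+](=O)[O-]
Why: Electrophilic aromatic nitration directed ortho to the phenol, the para position being blocked by the acetyl group; this one substituent later provides both the SNAr activation and the radical precursor.

Step 5
Reactants: 7 1-(4-hydroxy-3-methoxy-5-nitrophenyl)ethanone
Product: 9 1-(4-chloro-3-methoxy-5-nitrophenyl)ethanone, via aryloxymethyleneiminium chloride 8 (not isolated)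
Conditions: (COCl)2, DMF, CH2Cl2, −40 °C to reflux
Reagents that add atoms: oxalyl chloride, ClC(=O)C(=O)Cl
Why: Chlorodehydroxylation of an ortho-nitrophenol with the Vilsmeier reagent: O-attack gives the iminium salt 8, and chloride then displaces the activated oxygen leaving group at the carbon ortho to nitro and para to acetyl (SNAr), regenerating DMF. Starting cold is meant to keep the reagent away from the methyl ketone.

Step 6
Reactants: 5 (1S)-1-[3,5-dimethoxy-4-(triisopropylsilyloxy)phenyl]prop-2-en-1-ol; 9 1-(4-chloro-3-methoxy-5-nitrophenyl)ethanone
Product: 11 1-[4-({(1S)-1-[3,5-dimethoxy-4-(triisopropylsilyloxy)phenyl]prop-2-en-1-yl}oxy)-3-methoxy-5-nitrophenyl]ethanone, via potassium alkoxide 10 (not isolated)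
Conditions: KN(SiMe3)2 (1 equiv), THF, −78 °C; then added to 9, THF, −40 to 0 °C
Reagents that add atoms: none
Why: SNAr (addition–elimination) at a chloride activated by an ortho nitro and a para acetyl group. One equivalent of base and inverse addition into excess electrophile should keep free base away from the methyl ketone, and since the carbinol C–O bond is not broken the (S) configuration is retained.

Step 7
Reactants: 11 1-[4-({(1S)-1-[3,5-dimethoxy-4-(triisopropylsilyloxy)phenyl]prop-2-en-1-yl}oxy)-3-methoxy-5-nitrophenyl]ethanone
Product: 12 1-[3-amino-4-({(1S)-1-[3,5-dimethoxy-4-(triisopropylsilyloxy)phenyl]prop-2-en-1-yl}oxy)-5-methoxyphenyl]ethanone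
Conditions: Zn dust (excess), NH4Cl, THF/MeOH/H2O, 0 °C to rt
Reagents that add atoms: none
Why: Dissolving-metal reduction of a nitroarene under near-neutral buffered conditions, chosen because it should leave the terminal alkene, the ketone, the silyl ether and the acid-sensitive allylic benzylic ether untouched; excess zinc is meant to carry the hydroxylamine stage through to the aniline.

Step 8
Reactants: 12 1-[3-amino-4-({(1S)-1-[3,5-dimethoxy-4-(triisopropylsilyloxy)phenyl]prop-2-en-1-yl}oxy)-5-methoxyphenyl]ethanone
Product: 13 5-acetyl-2-({(1S)-1-[3,5-dimethoxy-4-(triisopropylsilyloxy)phenyl]prop-2-en-1-yl}oxy)-3-methoxybenzenediazonium tetrafluoroborate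
Conditions: NOBF4 (1 equiv), MeCN/CH2Cl2, −40 to −10 °C; precipitation with cold Et2O, used at once
Reagents that add atoms: nitrosonium tetrafluoroborate, N#[O+].F[B-](F)(F)F
Why: Anhydrous diazotisation of an aniline with a nitrosonium salt, which forms only water and needs no mineral acid; the salt is to be kept cold and used directly because the ether carbon is ionisable.

Step 9
Reactants: 13 5-acetyl-2-({(1S)-1-[3,5-dimethoxy-4-(triisopropylsilyloxy)phenyl]prop-2-en-1-yl}oxy)-3-methoxybenzenediazonium tetrafluoroborate; 14 TEMPO (2,2,6,6-tetramethylpiperidin-1-yloxyl)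
Product: 16 1-{(2S,3R)-2-[3,5-dimethoxy-4-(triisopropylsilyloxy)phenyl]-7-methoxy-3-{[(2,2,6,6-tetramethylpiperidin-1-yl)oxy]methyl}-2,3-dihydro-1-benzofuran-5-yl}ethanone, via TEMPONa 15 (not isolated)
Conditions: 14, Na, THF, rt (gives 15); 15 added over 2 h to 13, PhCF3, 0 °C to rt
Reagents that add atoms: none
Why: TEMPONa 15 transfers one electron to the diazonium ion of 13, which loses N2 and gives the ring A aryl radical at C3a together with one equivalent of TEMPO; this is the TEMPONa-induced radical oxyarylation of arenediazonium salts, here in its intramolecular form on an ortho-allyloxy arenediazonium salt. The radical adds to the internal vinyl carbon in a 5-exo-trig closure that forms the C3–C3a bond and the dihydrofuran ring, a cyclisation of the ortho-allyloxyphenyl type that is among the fastest radical ring closures. The exocyclic primary radical is then captured by the persistent TEMPO radical, forming the CH2–O bond. C3 is the only new stereocentre and is controlled by C2: in the chair-like transition state of a 5-hexenyl-type closure the ring B aryl group on C2 sits pseudo-equatorial, so the new CH2 arm develops trans to it and gives (2S,3R), while C2 is not touched. The step needs ring closure to outrun direct coupling of the aryl radical with TEMPO, which slow addition of 15 secures by keeping the nitroxide concentration low, and exo over endo attack, which the three-atom tether secures. A minor cis isomer is to be expected and must be removed by chromatography here, because C3 cannot be corrected later.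

Step 10
Reactants: 16 1-{(2S,3R)-2-[3,5-dimethoxy-4-(triisopropylsilyloxy)phenyl]-7-methoxy-3-{[(2,2,6,6-tetramethylpiperidin-1-yl)oxy]methyl}-2,3-dihydro-1-benzofuran-5-yl}ethanone
Product: 17 1-{(2S,3R)-2-[3,5-dimethoxy-4-(triisopropylsilyloxy)phenyl]-3-(hydroxymethyl)-7-methoxy-2,3-dihydro-1-benzofuran-5-yl}ethanone
Conditions: Zn, AcOH/THF/H2O (3:1:1), 60 °C
Reagents that add atoms: none
Why: Reductive cleavage of the N–O bond of an O-alkyl hydroxylamine by zinc in acetic acid; a simple aryl methyl ketone and a hindered aryl silyl ether should survive, and neither stereocentre is involved.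

Step 11
Reactants: 17 1-{(2S,3R)-2-[3,5-dimethoxy-4-(triisopropylsilyloxy)phenyl]-3-(hydroxymethyl)-7-methoxy-2,3-dihydro-1-benzofuran-5-yl}ethanone
Product: 18 1-[(2S,3R)-2-(4-hydroxy-3,5-dimethoxyphenyl)-3-(hydroxymethyl)-7-methoxy-2,3-dihydro-1-benzofuran-5-yl]ethanone
Conditions: Bu4NF, AcOH, THF, 0 °C
Reagents that add atoms: none
Why: Fluoride cleavage of an aryl silyl ether; the acetic acid buffer protonates the phenoxide as it forms, so that ring opening at C2 through a quinone methide should have little chance, and the step gives the target.

## Compound list

1 | syringaldehyde (4-hydroxy-3,5-dimethoxybenzaldehyde) | COc1cc(C=O)cc(OC)c1O | starting material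
2 | 3,5-dimethoxy-4-(triisopropylsilyloxy)benzaldehyde | COc1cc(C=O)cc(OC)c1O[Si](C(C)C)(C(C)C)C(C)C | intermediate
3 | vinylmagnesium bromide | C=C[Mg]Br | starting material
4 | racemic 1-[3,5-dimethoxy-4-(triisopropylsilyloxy)phenyl]prop-2-en-1-ol | C=CC(O)c1cc(OC)c(O[Si](C(C)C)(C(C)C)C(C)C)c(OC)c1 | intermediate
5 | (1S)-1-[3,5-dimethoxy-4-(triisopropylsilyloxy)phenyl]prop-2-en-1-ol | C=C[C@H](O)c1cc(OC)c(O[Si](C(C)C)(C(C)C)C(C)C)c(OC)c1 | intermediate
6 | acetovanillone (1-(4-hydroxy-3-methoxyphenyl)ethanone) | CC(=O)c1ccc(O)c(OC)c1 | starting material
7 | 1-(4-hydroxy-3-methoxy-5-nitrophenyl)ethanone | CC(=O)c1cc(OC)c(O)c([N+](=O)[O-])c1 | intermediate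
8 | N-[(4-acetyl-2-methoxy-6-nitrophenoxy)methylidene]-N-methylmethanaminium chloride | CC(=O)c1cc(OC)c(OC=[N+](C)C)c([N+](=O)[O-])c1.[Cl-] | intermediate (not isolated)
9 | 1-(4-chloro-3-methoxy-5-nitrophenyl)ethanone | CC(=O)c1cc(OC)c(Cl)c([N+](=O)[O-])c1 | intermediate
10 | potassium (1S)-1-[3,5-dimethoxy-4-(triisopropylsilyloxy)phenyl]prop-2-en-1-olate | C=C[C@H]([O-])c1cc(OC)c(O[Si](C(C)C)(C(C)C)C(C)C)c(OC)c1.[K+] | intermediate (not isolated)
11 | 1-[4-({(1S)-1-[3,5-dimethoxy-4-(triisopropylsilyloxy)phenyl]prop-2-en-1-yl}oxy)-3-methoxy-5-nitrophenyl]ethanone | C=C[C@H](Oc1c(OC)cc(C(C)=O)cc1[N+](=O)[O-])c1cc(OC)c(O[Si](C(C)C)(C(C)C)C(C)C)c(OC)c1 | intermediate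
12 | 1-[3-amino-4-({(1S)-1-[3,5-dimethoxy-4-(triisopropylsilyloxy)phenyl]prop-2-en-1-yl}oxy)-5-methoxyphenyl]ethanone | C=C[C@H](Oc1c(OC)cc(C(C)=O)cc1N)c1cc(OC)c(O[Si](C(C)C)(C(C)C)C(C)C)c(OC)c1 | intermediate
13 | 5-acetyl-2-({(1S)-1-[3,5-dimethoxy-4-(triisopropylsilyloxy)phenyl]prop-2-en-1-yl}oxy)-3-methoxybenzenediazonium tetrafluoroborate | C=C[C@H](Oc1c(OC)cc(C(C)=O)cc1[N+]#N)c1cc(OC)c(O[Si](C(C)C)(C(C)C)C(C)C)c(OC)c1.F[B-](F)(F)F | intermediate
14 | TEMPO (2,2,6,6-tetramethylpiperidin-1-yloxyl) | CC1(C)CCCC(C)(C)N1[O] | starting material
15 | TEMPONa (sodium 2,2,6,6-tetramethylpiperidin-1-olate) | CC1(C)CCCC(C)(C)N1[O-].[Na+] | intermediate (not isolated)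
16 | 1-{(2S,3R)-2-[3,5-dimethoxy-4-(triisopropylsilyloxy)phenyl]-7-methoxy-3-{[(2,2,6,6-tetramethylpiperidin-1-yl)oxy]methyl}-2,3-dihydro-1-benzofuran-5-yl}ethanone | COc1cc([C@H]2Oc3c(OC)cc(C(C)=O)cc3[C@@H]2CON2C(C)(C)CCCC2(C)C)cc(OC)c1O[Si](C(C)C)(C(C)C)C(C)C | intermediate
17 | 1-{(2S,3R)-2-[3,5-dimethoxy-4-(triisopropylsilyloxy)phenyl]-3-(hydroxymethyl)-7-methoxy-2,3-dihydro-1-benzofuran-5-yl}ethanone | COc1cc([C@H]2Oc3c(OC)cc(C(C)=O)cc3[C@@H]2CO)cc(OC)c1O[Si](C(C)C)(C(C)C)C(C)C | intermediate
18 | 1-[(2S,3R)-2-(4-hydroxy-3,5-dimethoxyphenyl)-3-(hydroxymethyl)-7-methoxy-2,3-dihydro-1-benzofuran-5-yl]ethanone | COc1cc([C@H]2Oc3c(OC)cc(C(C)=O)cc3[C@@H]2CO)cc(OC)c1O | target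

## Step count and least certain steps

Total step count: 11. Longest linear sequence: 9 steps (steps 1, 2, 3, 6, 7, 8, 9, 10, 11, from syringaldehyde 1).

**Step 9 (key step).** Three things may go wrong.
- TEMPONa may act as a base towards the acetyl group, or add to the terminal diazonium nitrogen, in place of transferring an electron.
- The aryl radical may be intercepted before it cyclises, or may attack ring B.
- The preference for trans closure may be incomplete, which costs material in the separation; the fallback below does not cure this.

The fallback sets out from 13 and exchanges the reductant and the radical trap. Sodium iodide in acetone at 0 °C reduces the diazonium ion without any base present. The same aryl radical cyclises and iodine-atom transfer should give 1-{(2S,3S)-2-[3,5-dimethoxy-4-(triisopropylsilyloxy)phenyl]-3-(iodomethyl)-7-methoxy-2,3-dihydro-1-benzofuran-5-yl}ethanone F1, by the iodide-induced atom-transfer cyclisation of ortho-allyloxy arenediazonium salts. CsOAc in DMF then displaces iodide to give {(2S,3R)-5-acetyl-2-[3,5-dimethoxy-4-(triisopropylsilyloxy)phenyl]-7-methoxy-2,3-dihydro-1-benzofuran-3-yl}methyl acetate F2. K2CO3 in MeOH at 0 °C removes the acetyl group, and the sequence comes back to the route at 17.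

**Step 6.** The alkoxide 10 may deprotonate the methyl ketone of 9, leading to aldol condensation and loss of the nucleophile. It may also isomerise by proton shift to the enolate of the ethyl ketone, and substitution at a chloride flanked by two ortho groups may be slow.

The fallback forms the same O–C bond from the alkyl side under weakly basic conditions. It sets out from 2 and 7 and needs neither 5 nor 9. A Horner–Wadsworth–Emmons reaction of 2 with triethyl phosphonoacetate and NaH gives ethyl (2E)-3-[3,5-dimethoxy-4-(triisopropylsilyloxy)phenyl]prop-2-enoate F3. Reduction with iBu2AlH gives (2E)-3-[3,5-dimethoxy-4-(triisopropylsilyloxy)phenyl]prop-2-en-1-ol F4, and methyl chloroformate with pyridine gives (2E)-3-[3,5-dimethoxy-4-(triisopropylsilyloxy)phenyl]prop-2-en-1-yl methyl carbonate F5. Enantioselective allylic etherification of F5 with the sodium salt of 7, catalysed by [Ir(cod)Cl]2 and a chiral phosphoramidite ligand of the enantiomeric series that delivers the (S)-branched ether, comes back to the route at 11. The hindered, weakly nucleophilic phenoxide is the open point of this fallback.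

**Step 8.** Once the aryloxy group carries a diazonium substituent it becomes a very good leaving group, so the allylic benzylic ether may be lost by ionisation. Ring B may also be oxidised by the nitrosonium ion or undergo azo coupling.

The fallback sets out from 12 and never accumulates a diazonium salt. Aprotic diazotisation with tBuONO in the presence of CuBr2 in MeCN at 0 °C generates the aryl radical in the flask. It cyclises and takes bromine from CuBr2 to give 1-{(2S,3S)-3-(bromomethyl)-2-[3,5-dimethoxy-4-(triisopropylsilyloxy)phenyl]-7-methoxy-2,3-dihydro-1-benzofuran-5-yl}ethanone F6. HCO2Na in DMF at 60 °C gives {(2S,3R)-5-acetyl-2-[3,5-dimethoxy-4-(triisopropylsilyloxy)phenyl]-7-methoxy-2,3-dihydro-1-benzofuran-3-yl}methyl formate F7. KHCO3 in MeOH cleaves the formate, and the sequence comes back to the route at 17.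

**Step 5.** The Vilsmeier reagent may attack the methyl ketone (chloroformylation of the enolisable acetyl group) in competition with the ipso substitution.

The fallback sets out from 7 and separates activation from substitution. Tf2O and pyridine in CH2Cl2 at 0 °C give 4-acetyl-2-methoxy-6-nitrophenyl trifluoromethanesulfonate F8. LiCl in DMF at 80 °C then displaces the triflate at the doubly activated carbon by SNAr, and the sequence comes back to the route at 9.

**Step 3.** Acylation of the bulky aryl carbinol may be slow or poorly selective, leaving alcohol of insufficient enantiopurity.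

The fallback sets out from 2 and 3 and replaces the resolution by an asymmetric C–C bond formation. Transmetallation of 3 with ZnCl2 gives divinylzinc F9, which adds to 2 under catalysis by a chiral β-amino alcohol of the enantiomeric series that delivers the (S)-carbinol. The sequence comes back to the route at 5.

## Further compounds

F1 | step 9 | 1-{(2S,3S)-2-[3,5-dimethoxy-4-(triisopropylsilyloxy)phenyl]-3-(iodomethyl)-7-methoxy-2,3-dihydro-1-benzofuran-5-yl}ethanone | COc1cc([C@H]2Oc3c(OC)cc(C(C)=O)cc3[C@@H]2CI)cc(OC)c1O[Si](C(C)C)(C(C)C)C(C)C
F2 | step 9 | {(2S,3R)-5-acetyl-2-[3,5-dimethoxy-4-(triisopropylsilyloxy)phenyl]-7-methoxy-2,3-dihydro-1-benzofuran-3-yl}methyl acetate | COc1cc([C@H]2Oc3c(OC)cc(C(C)=O)cc3[C@@H]2COC(C)=O)cc(OC)c1O[Si](C(C)C)(C(C)C)C(C)C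
F3 | step 6 | ethyl (2E)-3-[3,5-dimethoxy-4-(triisopropylsilyloxy)phenyl]prop-2-enoate | CCOC(=O)/C=C/c1cc(OC)c(O[Si](C(C)C)(C(C)C)C(C)C)c(OC)c1
F4 | step 6 | (2E)-3-[3,5-dimethoxy-4-(triisopropylsilyloxy)phenyl]prop-2-en-1-ol | OC/C=C/c1cc(OC)c(O[Si](C(C)C)(C(C)C)C(C)C)c(OC)c1
F5 | step 6 | (2E)-3-[3,5-dimethoxy-4-(triisopropylsilyloxy)phenyl]prop-2-en-1-yl methyl carbonate | COC(=O)OC/C=C/c1cc(OC)c(O[Si](C(C)C)(C(C)C)C(C)C)c(OC)c1
F6 | step 8 | 1-{(2S,3S)-3-(bromomethyl)-2-[3,5-dimethoxy-4-(triisopropylsilyloxy)phenyl]-7-methoxy-2,3-dihydro-1-benzofuran-5-yl}ethanone | COc1cc([C@H]2Oc3c(OC)cc(C(C)=O)cc3[C@@H]2CBr)cc(OC)c1O[Si](C(C)C)(C(C)C)C(C)C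
F7 | step 8 | {(2S,3R)-5-acetyl-2-[3,5-dimethoxy-4-(triisopropylsilyloxy)phenyl]-7-methoxy-2,3-dihydro-1-benzofuran-3-yl}methyl formate | COc1cc([C@H]2Oc3c(OC)cc(C(C)=O)cc3[C@@H]2COC=O)cc(OC)c1O[Si](C(C)C)(C(C)C)C(C)C
F8 | step 5 | 4-acetyl-2-methoxy-6-nitrophenyl trifluoromethanesulfonate | CC(=O)c1cc(OC)c(OS(=O)(=O)C(F)(F)F)c([N+](=O)[O-])c1
F9 | step 3 | divinylzinc | C=C[Zn]C=C
A1 | alternative 1 | methyl (2S,3R)-2-[4-(tert-butyldimethylsilyloxy)-3,5-dimethoxyphenyl]-3-(tert-butyldimethylsilyloxymethyl)-7-methoxy-2,3-dihydro-1-benzofuran-5-carboxylate | COc1cc([C@H]2Oc3c(OC)cc(C(=O)OC)cc3[C@@H]2CO[Si](C)(C)C(C)(C)C)cc(OC)c1O[Si](C)(C)C(C)(C)C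
A2 | alternative 1 | tert-butyl{[(2S,3R)-2-[4-(tert-butyldimethylsilyloxy)-3,5-dimethoxyphenyl]-3-(tert-butyldimethylsilyloxymethyl)-2,3-dihydrofuran-5-yl]oxy}dimethylsilane | COc1cc([C@H]2OC(O[Si](C)(C)C(C)(C)C)=C[C@@H]2CO[Si](C)(C)C(C)(C)C)cc(OC)c1O[Si](C)(C)C(C)(C)C
A3 | alternative 1 | methyl 3-methoxy-2-oxo-2H-pyran-5-carboxylate | COC(=O)C1=COC(=O)C(OC)=C1
A4 | alternative 2 | methyl (2S,3S)-5-bromo-2-[3,5-dimethoxy-4-(pivaloyloxy)phenyl]-7-methoxy-2,3-dihydro-1-benzofuran-3-carboxylate | COc1cc([C@H]2Oc3c(OC)cc(Br)cc3[C@@H]2C(=O)OC)cc(OC)c1OC(=O)C(C)(C)C
A5 | alternative 2 | 4-[(2S)-6-bromo-8-methoxy-4-oxochroman-2-yl]-2,6-dimethoxyphenyl pivalate | O=C1C[C@@H](c2cc(OC)c(OC(=O)C(C)(C)C)c(OC)c2)Oc2c(OC)cc(Br)cc21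
A6 | alternative 3 | 1-{(2S,3R)-2-[3,5-dimethoxy-4-(methoxymethoxy)phenyl]-7-methoxy-3-(trityloxymethyl)-2,3-dihydro-1-benzofuran-5-yl}ethanone | COc1cc([C@H]2Oc3c(OC)cc(C(C)=O)cc3[C@@H]2COC(c2ccccc2)(c2ccccc2)c2ccccc2)cc(OC)c1OCOC
A7 | alternative 3 | 1-{4-fluoro-3-[(1S,2R)-1-hydroxy-1-[3,5-dimethoxy-4-(methoxymethoxy)phenyl]-3-(trityloxy)propan-2-yl]-5-methoxyphenyl}ethanone | COc1cc([C@@H](O)[C@@H](COC(c2ccccc2)(c2ccccc2)c2ccccc2)c2cc(C(C)=O)cc(OC)c2F)cc(OC)c1OCOC
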